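**Plan**
- Retrosynthesis: the exocyclic C3=CH(aryl) bond is cut first (aldol condensation with the syringaldehyde unit). The lactone ring (oxolan-2-one numbering O1, C2, C3, C4, C5) is then opened at two bonds at once, O1–C5 and C3–C4.
- Enabling feature: C5 (the OCH2 carbon) lies next to the stereocentre C4 and can briefly be a thionium carbon, while C2/C3 are the two carbons of a ketene. The ring atoms O1–C2–C3 and C4–C5 therefore map onto dichloroketene plus a (Z)-alkenyl sulfoxide, joined through a six-membered [3,3] array C3=C2–O–S–C5=C4.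
- Forward order: benzyl bromide → arylpropyne → alkynyl sulfoxide → (Z)-alkenyl sulfoxide → lactone ring closed in one operation → Cl and S helpers removed → arylidene by aldol addition and elimination → desilylation.
- Stereochemistry: C4 comes from the sulfur stereocentre of (1R,2S,5R)-menthyl (S)-p-toluenesulfinate by sulfur-to-carbon chirality transfer. The E double bond comes from E1cB elimination.

Key step: step 4

Assumption: the sense of chirality transfer in step 4 is taken from the allylic-strain model given there; if the opposite sense were found, (1S,2R,5S)-menthyl (R)-p-toluenesulfinate would replace 3 with nothing else changed.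

**Step 1**
Reactants: 1 5-(bromomethyl)-1,2,3-trimethoxybenzene (3,4,5-trimethoxybenzyl bromide)
Product: 2 1,2,3-trimethoxy-5-(prop-2-yn-1-yl)benzene
Conditions: HC≡CMgBr (2 equiv), CuBr (10 mol %), THF, 65 °C
Reagents that add atoms: ethynylmagnesium bromide, C#C[Mg]Br
Why: Copper-catalysed sp–sp3 cross-coupling of a reactive benzylic bromide with an alkynyl Grignard reagent should give the 3-arylpropyne, the excess of the Grignard reagent limiting a second benzylation.

**Step 2**
Reactants: 2 1,2,3-trimethoxy-5-(prop-2-yn-1-yl)benzene; 3 (1R,2S,5R)-menthyl (S)-4-methylbenzenesulfinate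
Product: 5 1,2,3-trimethoxy-5-{3-[(S)-4-methylbenzenesulfinyl]prop-2-yn-1-yl}benzene, via alkynylmagnesium bromide 4 (not isolated)
Conditions: EtMgBr (1.05 equiv), THF, 0 °C to rt; then added to 3, toluene, −20 °C
Reagents that add atoms: none
Why: Andersen sulfoxide synthesis, in which the alkynyl Grignard reagent displaces menthoxide at sulfur with clean inversion, so the sulfur stereocentre is taken from the sulfinate; low temperature and inverse addition should suppress propargyl-to-allenyl isomerisation.

**Step 3**
Reactants: 5 1,2,3-trimethoxy-5-{3-[(S)-4-methylbenzenesulfinyl]prop-2-yn-1-yl}benzene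
Product: 6 1,2,3-trimethoxy-5-{(2Z)-3-[(R)-4-methylbenzenesulfinyl]prop-2-en-1-yl}benzene
Conditions: H2 (1 atm), RhCl(PPh3)3 (5 mol %), benzene, rt
Reagents that add atoms: none
Why: Homogeneous syn semi-hydrogenation of a 1-alkynyl sulfoxide should stop at the (Z)-alkene without touching sulfur, whose descriptor changes from S to R only because the CIP ranks of the carbon substituents change.

**Step 4**
Reactants: 6 1,2,3-trimethoxy-5-{(2Z)-3-[(R)-4-methylbenzenesulfinyl]prop-2-en-1-yl}benzene
Product: 9 (4S,5R)-3,3-dichloro-5-[(4-methylphenyl)sulfanyl]-4-[(3,4,5-trimethoxyphenyl)methyl]oxolan-2-one (4,5-cis), via acyloxysulfonium enolate 7 (not isolated), via thionium carboxylate 8 (not isolated)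
Conditions: Cl3CCOCl (2.5 equiv), Zn–Cu couple (5 equiv), THF, −45 °C to 0 °C
Reagents that add atoms: trichloroacetyl chloride, ClC(=O)C(Cl)(Cl)Cl (delivered as dichloroketene, ClC(Cl)=C=O)
Why: The sulfinyl oxygen of 6 adds to the central carbon of dichloroketene (made in the flask from Cl3CCOCl and zinc) to give the acyloxysulfonium enolate 7, which undergoes a [3,3]-sigmatropic shift through the chair array Cl2C=C(O−)–O–S+–CH=CH, forming the C3–C4 bond as the S–O bond breaks and leaving the thionium carboxylate 8. The carboxylate, which now holds the former sulfinyl oxygen, adds to the thionium carbon, closing the lactone ring in a 5-exo-trig mode by forming the O1–C5 bond; the whole event is the Marino lactonization, an additive Pummerer reaction related to the Claisen rearrangement. The new stereocentre C4 is controlled by the stereogenic sulfur: in the (Z)-alkenyl sulfoxide, allylic 1,3-strain puts the sulfur lone pair in the alkene plane next to the CH2Ar group, so the S–O bond and the p-tolyl group lie on opposite faces and the enolate can only reach the face carrying oxygen. For (R)-sulfur and a Z double bond this should give the configuration the target needs (named 4S in 9 only because CCl2 outranks C5). The second new centre C5 is set by suprafacial collapse of the ion pair (arylthio cis to the benzyl group) and is removed in step 5. The sigmatropic path must outrun [2+2] addition of the ketene to the alkene and vinylogous Pummerer deprotonation at the allylic-benzylic CH2; the high electrophilicity of dichloroketene, the enolate stabilisation by two chlorine atoms and the absence of base should secure this.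

**Step 5**
Reactants: 9 (4S,5R)-3,3-dichloro-5-[(4-methylphenyl)sulfanyl]-4-[(3,4,5-trimethoxyphenyl)methyl]oxolan-2-one
Product: 12 (4R)-4-[(3,4,5-trimethoxyphenyl)methyl]oxolan-2-one, via monochloro lactone 10 (not isolated), via dechlorinated thio lactone 11 (not isolated)
Conditions: Bu3SnH (4 equiv), AIBN (cat.), toluene, 110 °C
Reagents that add atoms: none
Why: Radical chain reduction in which the tributyltin radical should abstract both α-carbonyl chlorines and then the arylthio group of the O,S-acetal carbon (an oxygen-stabilised radical), while C4 is never a radical centre and keeps its configuration (descriptor R after the CIP change).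

**Step 6**
Reactants: 13 4-hydroxy-3,5-dimethoxybenzaldehyde (syringaldehyde)
Product: 14 4-[(tert-butyldimethylsilyl)oxy]-3,5-dimethoxybenzaldehyde
Conditions: TBSCl, imidazole, DMF, rt
Reagents that add atoms: tert-butyldimethylsilyl chloride, CC(C)(C)[Si](C)(C)Cl
Why: Imidazole-promoted silylation masks the phenol, which would otherwise quench the lactone enolate and deactivate the aldehyde as its phenoxide.

**Step 7**
Reactants: 12 (4R)-4-[(3,4,5-trimethoxyphenyl)methyl]oxolan-2-one; 14 4-[(tert-butyldimethylsilyl)oxy]-3,5-dimethoxybenzaldehyde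
Product: 16 (3S,4R)-3-{[4-(tert-butyldimethylsilyloxy)-3,5-dimethoxyphenyl](hydroxy)methyl}-4-[(3,4,5-trimethoxyphenyl)methyl]oxolan-2-one (3,4-trans, both carbinol epimers), via lithium enolate 15 (not isolated)
Conditions: LiN(iPr)2 (LDA), THF, −78 °C; then 14, −78 °C
Reagents that add atoms: none
Why: Directed aldol addition of a lactone lithium enolate to a non-enolisable aryl aldehyde, the aldehyde entering C3 anti to the C4 benzyl group; C4 is not acidic under these conditions, and the C3 and carbinol centres are lost in step 8.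

**Step 8**
Reactants: 16 (3S,4R)-3-{[4-(tert-butyldimethylsilyloxy)-3,5-dimethoxyphenyl](hydroxy)methyl}-4-[(3,4,5-trimethoxyphenyl)methyl]oxolan-2-one
Product: 18 (3E,4R)-3-{[4-(tert-butyldimethylsilyloxy)-3,5-dimethoxyphenyl]methylidene}-4-[(3,4,5-trimethoxyphenyl)methyl]oxolan-2-one, via mesylate 17 (not isolated)
Conditions: MsCl, Et3N, CH2Cl2, 0 °C; then DBU, rt
Reagents that add atoms: none
Why: Sulfonylation followed by E1cB elimination (second half of an aldol condensation) should give the conjugated exocyclic alkene as the E isomer, with the aryl group anti to the lactone carbonyl, from either carbinol epimer.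

**Step 9**
Reactants: 18 (3E,4R)-3-{[4-(tert-butyldimethylsilyloxy)-3,5-dimethoxyphenyl]methylidene}-4-[(3,4,5-trimethoxyphenyl)methyl]oxolan-2-one
Product: 19 (3E,4R)-3-[(4-hydroxy-3,5-dimethoxyphenyl)methylidene]-4-[(3,4,5-trimethoxyphenyl)methyl]oxolan-2-one (CNP0198204.1)
Conditions: Bu4NF, AcOH, THF, 0 °C
Reagents that add atoms: none
Why: Fluoride cleaves the aryl silyl ether, and buffering with AcOH should prevent base-induced migration of the double bond into the ring or loss of configuration at C4.

**Compound list**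
1 | 5-(bromomethyl)-1,2,3-trimethoxybenzene | COc1cc(CBr)cc(OC)c1OC | starting material
2 | 1,2,3-trimethoxy-5-(prop-2-yn-1-yl)benzene | COc1cc(CC#C)cc(OC)c1OC | intermediate
3 | (1R,2S,5R)-2-isopropyl-5-methylcyclohexyl (S)-4-methylbenzenesulfinate | C[C@@H]1CC[C@H]([C@@H](C1)O[S@](=O)c1ccc(C)cc1)C(C)C | starting material
4 | bromo[3-(3,4,5-trimethoxyphenyl)prop-1-yn-1-yl]magnesium | COc1cc(CC#C[Mg]Br)cc(OC)c1OC | intermediate
5 | 1,2,3-trimethoxy-5-{3-[(S)-4-methylbenzenesulfinyl]prop-2-yn-1-yl}benzene | COc1cc(CC#C[S@@](=O)c2ccc(C)cc2)cc(OC)c1OC | intermediate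
6 | 1,2,3-trimethoxy-5-{(2Z)-3-[(R)-4-methylbenzenesulfinyl]prop-2-en-1-yl}benzene | COc1cc(C/C=C\[S@@](=O)c2ccc(C)cc2)cc(OC)c1OC | intermediate
7 | (R)-[(2,2-dichloro-1-oxidoethenyl)oxy](4-methylphenyl)[(1Z)-3-(3,4,5-trimethoxyphenyl)prop-1-en-1-yl]sulfonium (zwitterion) | [O-]C(=C(Cl)Cl)O[S@@+](c1ccc(C)cc1)/C=C\Cc1cc(OC)c(OC)c(OC)c1 | intermediate
8 | (3S)-2,2-dichloro-4-[(4-methylphenyl)sulfaniumylidene]-3-[(3,4,5-trimethoxyphenyl)methyl]butanoate (zwitterion) | [O-]C(=O)C(Cl)(Cl)[C@H](C=[S+]c1ccc(C)cc1)Cc1cc(OC)c(OC)c(OC)c1 | intermediate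
9 | (4S,5R)-3,3-dichloro-5-[(4-methylphenyl)sulfanyl]-4-[(3,4,5-trimethoxyphenyl)methyl]oxolan-2-one | Cc1ccc(S[C@H]2OC(=O)C(Cl)(Cl)[C@H]2Cc2cc(OC)c(OC)c(OC)c2)cc1 | intermediate
10 | (4S,5R)-3-chloro-5-[(4-methylphenyl)sulfanyl]-4-[(3,4,5-trimethoxyphenyl)methyl]oxolan-2-one (C3 epimers) | Cc1ccc(S[C@H]2OC(=O)C(Cl)[C@H]2Cc2cc(OC)c(OC)c(OC)c2)cc1 | intermediate
11 | (4R,5R)-5-[(4-methylphenyl)sulfanyl]-4-[(3,4,5-trimethoxyphenyl)methyl]oxolan-2-one | Cc1ccc(S[C@H]2OC(=O)C[C@H]2Cc2cc(OC)c(OC)c(OC)c2)cc1 | intermediate
12 | (4R)-4-[(3,4,5-trimethoxyphenyl)methyl]oxolan-2-one | COc1cc(C[C@H]2COC(=O)C2)cc(OC)c1OC | intermediate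
13 | 4-hydroxy-3,5-dimethoxybenzaldehyde | COc1cc(C=O)cc(OC)c1O | starting material
14 | 4-[(tert-butyldimethylsilyl)oxy]-3,5-dimethoxybenzaldehyde | COc1cc(C=O)cc(OC)c1O[Si](C)(C)C(C)(C)C | intermediate
15 | lithium (4R)-4-[(3,4,5-trimethoxyphenyl)methyl]-4,5-dihydrofuran-2-olate | COc1cc(C[C@H]2COC(O[Li])=C2)cc(OC)c1OC | intermediate
16 | (3S,4R)-3-{[4-(tert-butyldimethylsilyloxy)-3,5-dimethoxyphenyl](hydroxy)methyl}-4-[(3,4,5-trimethoxyphenyl)methyl]oxolan-2-one (carbinol epimers) | COc1cc(C[C@H]2COC(=O)[C@@H]2C(O)c2cc(OC)c(O[Si](C)(C)C(C)(C)C)c(OC)c2)cc(OC)c1OC | intermediate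
17 | methanesulfonate of 16 at the carbinol oxygen | COc1cc(C[C@H]2COC(=O)[C@@H]2C(OS(C)(=O)=O)c2cc(OC)c(O[Si](C)(C)C(C)(C)C)c(OC)c2)cc(OC)c1OC | intermediate
18 | (3E,4R)-3-{[4-(tert-butyldimethylsilyloxy)-3,5-dimethoxyphenyl]methylidene}-4-[(3,4,5-trimethoxyphenyl)methyl]oxolan-2-one | COc1cc(/C=C2/C(=O)OC[C@@H]2Cc2cc(OC)c(OC)c(OC)c2)cc(OC)c1O[Si](C)(C)C(C)(C)C | intermediate
19 | (3E,4R)-3-[(4-hydroxy-3,5-dimethoxyphenyl)methylidene]-4-[(3,4,5-trimethoxyphenyl)methyl]oxolan-2-one | COc1cc(/C=C2/C(=O)OC[C@@H]2Cc2cc(OC)c(OC)c(OC)c2)cc(OC)c1O | target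

**Step count**
Total steps: 9. Longest linear sequence: 8 (steps 1 to 5 and 7 to 9; step 6 is a one-step side branch).

**Steps most likely to fail**

Step 4. Chirality transfer may be incomplete if a second rotamer or a boat array competes. The activated sulfonium may also lose a proton from the allylic-benzylic CH2 (vinylogous Pummerer path), or the double bond may drift out of conjugation with sulfur under the zinc chloride formed, after which the allylic sulfoxide would racemise at sulfur. The fallback replaces sulfur-to-carbon transfer by auxiliary-controlled alkylation. It sets out from 1 and returns at 12. The sodium enolate of (4R)-4-benzyl-3-(4-tert-butoxy-4-oxobutanoyl)-1,3-oxazolidin-2-one (NaN(SiMe3)2, THF, −78 °C) would be alkylated with 1 on the face away from the auxiliary benzyl group (Evans alkylation). This should give (4R)-4-benzyl-3-{(2R)-4-tert-butoxy-4-oxo-2-[(3,4,5-trimethoxyphenyl)methyl]butanoyl}-1,3-oxazolidin-2-one F1. LiBH4 in Et2O with one equivalent of water should then cleave the imide reductively to tert-butyl (3R)-4-hydroxy-3-[(3,4,5-trimethoxyphenyl)methyl]butanoate F2. CF3CO2H in CH2Cl2 should close this to lactone 12.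

Step 2. The magnesium menthoxide formed may shift the doubly activated propargylic-benzylic protons of 5 and convert it into the allenyl sulfoxide, and a second equivalent of Grignard reagent may attack the product at sulfur. The fallback avoids the alkynyl sulfoxide altogether. It sets out from 2 and returns at 6. Iodination of 2 (N-iodosuccinimide, AgNO3 cat., acetone) should give 5-(3-iodoprop-2-yn-1-yl)-1,2,3-trimethoxybenzene F3. cis-Reduction with diimide (2-nitrobenzenesulfonylhydrazide, Et3N) should give 5-[(2Z)-3-iodoprop-2-en-1-yl]-1,2,3-trimethoxybenzene F4. Iodine–lithium exchange (t-BuLi, 2 equiv, Et2O, −78 °C) and addition of the alkenyllithium to sulfinate 3 should give 6, with retention of alkene geometry and inversion at sulfur.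

Step 5. The radical chain may stall after the two dechlorinations because homolysis of the C5–S bond is slow, and long heating may open the lactone. The fallback removes the two kinds of helper separately by electron transfer and by hydrogenolysis on nickel instead of in one radical chain. It sets out from 9 and returns at 12. Zn dust in AcOH at rt should dechlorinate 9 to 11, which is then isolated, and Raney Ni (W-2) in EtOH should cleave both C–S bonds to give 12. No compound outside the list is made (F0).

**Further compounds**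
F1 | step 4 | (4R)-4-benzyl-3-{(2R)-4-tert-butoxy-4-oxo-2-[(3,4,5-trimethoxyphenyl)methyl]butanoyl}-1,3-oxazolidin-2-one | COc1cc(C[C@H](CC(=O)OC(C)(C)C)C(=O)N2[C@H](Cc3ccccc3)COC2=O)cc(OC)c1OC
F2 | step 4 | tert-butyl (3R)-4-hydroxy-3-[(3,4,5-trimethoxyphenyl)methyl]butanoate | COc1cc(C[C@H](CC(=O)OC(C)(C)C)CO)cc(OC)c1OC
F3 | step 2 | 5-(3-iodoprop-2-yn-1-yl)-1,2,3-trimethoxybenzene | COc1cc(CC#CI)cc(OC)c1OC
F4 | step 2 | 5-[(2Z)-3-iodoprop-2-en-1-yl]-1,2,3-trimethoxybenzene | COc1cc(C/C=C\I)cc(OC)c1OC
F0 | step 5 | none | none
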